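The readings were generated by integration for an exercise, noise included.

Amounts are what two colleagues dispute over these flasks: how much electrophile, nucleophile and free base each one holds, and how much target those charges can still give.

| flask | electrophile | nucleophile | free base | remark | time |
|---|---|---|---|---|---|
| south | 0.23 M | 0.14 M | 0.115 M (fed, over 12 s) | run made earlier |  |
| north | 0.23 M | 0.27 M | 0.115 M (fed, over 12 s) | run made earlier |  |
| west | 0.23 M | 0.49 M | 0.115 M (fed, over 12 s) | run made earlier |  |
| south-west | 0.23 M | 0.345 M | 0.092 M (fed, over 12 s) | run made earlier |  |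
| epsilon | 0.50 M | 0.600 M | 0.0600 M (fed, over 12 s) |  | 2.5 min |
| zeta | 0.30 M | 0.120 M | 0.0600 M (fed, over 12 s) |  | 2.5 min |
| delta | 0.23 M | 0.600 M | 0.150 M (fed, over 12 s) |  | 2.5 min |
| theta | 0.30 M | 0.345 M | 0.0800 M (fed, over 50 s) |  | 2.5 min |
| gamma | 0.23 M | 0.345 M | 0.115 M (fed, over 12 s) |  | 2.5 min |
| alpha | 0.50 M | 0.345 M | 0.0800 M (fed, over 12 s) |  | 2.5 min |

| run | time / min | target / % | electrophile / % |
|---|---|---|---|
| south | 0.200 | 21.9 | 78.1 |
| south | 0.667 | 39.9 | 60.0 |
| south | 1.33 | 48.6 | 51.4 |
| south | 2.00 | 50.9 | 48.7 |
| south | 2.50 | 52.6 | 46.4 |
| north | 0.200 | 37.0 | 62.7 |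
| north | 0.417 | 54.6 | 45.4 |
| north | 0.667 | 64.5 | 35.7 |
| north | 1.33 | 72.9 | 24.9 |
| north | 2.50 | 81.0 | 18.5 |
| west | 0.200 | 55.6 | 44.6 |
| west | 0.417 | 76.2 | 22.0 |
| west | 0.667 | 87.7 | 14.0 |
| west | 1.33 | 95.9 | 3.7 |
| west | 2.50 | 99.5 | 1.1 |
| south-west | 0.200 | 43.8 | 54.7 |
| south-west | 0.667 | 73.5 | 26.6 |
| south-west | 1.33 | 85.8 | 17.2 |
| south-west | 2.00 | 86.1 | 14.0 |
| south-west | 2.50 | 89.6 | 11.2 |

(standard deviation of a reading: 1 percentage point)



* the flasks by amount of target, in percent of the electrophile charged, highest first, at 2.5 min (epsilon / zeta / delta / theta / gamma / alpha)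
* the amount of target, in percent of the electrophile charged of the flask you put first, at 2.5 min
* the amount of target, in percent of the electrophile charged of the flask you put last, at 2.5 min

The first colleague holds a rate view. Target at the first reading climbs with the nucleophile charge, from 21.9 % in the south run to 55.6 % in the west run, so she reads electrophile meeting nucleophile one for one, with nucleophile as the limiting reagent of zeta. To her a slow tail is merely a tail: the north run still gained 8.1 percentage points between its last two readings. Zeta, she says, heads for 40.0 %.

The second colleague counts acid instead. Each target takes one nucleophile and sets one acid free, and he reckons that this acid needs a partner, either free base or a further nucleophile, however the two share it. So each target costs two units out of the nucleophile and free base charged together. For zeta that gives 30.0 %. He calls half the sum of nucleophile and free base charged, taken against the electrophile charged and capped at 100 percent, the acid ceiling.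

The runs give him his argument. The south run has a ceiling of 55.4 % and a last reading of 52.6 %, and it gained just 1.7 points between its last two readings, though one-for-one counting would leave room up to 60.9 %. The north run's tail is heading for 83.7 % and stands at 81.0 %. His ceilings for the new flasks are 163 % for delta, so capped there by the electrophile, then >99.9 % for gamma, 70.8 % for theta, 66.0 % for epsilon, 42.5 % for alpha and 30.0 % for zeta.

The forecast stands on his side: delta > gamma > theta > epsilon > alpha > zeta, with 99.7 % for the first flask and 29.8 % for the last, which lies below the reckoned ceiling of zeta. Its ground: “The base takes it first, then a second nucleophile is lost as its unreactive salt.”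

The flasks give delta > gamma > theta > epsilon > alpha > zeta, with 99.9 % first and 31.0 % last. Zeta thus ends beside its ceiling of 30.0 %, lower than the 40.0 % of the rate view, and a run ten times as long makes no difference there. The rate view keeps the flasks whose ceiling reaches the whole charge: gamma holds 91.5 % at 2.50 min and 95.8 % at 25.0 min.

    nucleophile + acid set free ⇌ protonated nucleophile, settled at all times (K = 2200 M⁻¹)
    electrophile + nucleophile ⇌ acid set free + target (K = 3.50, k = 0.200 M⁻¹ s⁻¹)
    acid set free + free base ⇌ salt of the base, settled at all times (K = 9700 M⁻¹)

In zeta the shrinking supply of nucleophile is the main reason for the stop: with that supply held, the flask ends at 97.1 % instead of 31.0 %, which accounts for 96 % of what is missing.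

For the neighbour of zeta charged with 0.20 M of nucleophile, the extra charge lifts the ceiling by half its amount, to 43.3 %. That flask gives 44.5 % of target.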